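## Structural features

The target is an ent-labdane: a trans-fused decalin (ring A = C1–C5 and C10, ring B = C5–C10) with a six-carbon branched chain (C11–C16) on C9 that ends in a primary acetate at C15. Ring A carries an equatorial acetate at C2 and an axial free hydroxyl at C3; the two oxygens are cis to each other and both anti to the angular methyl C20, and C3 sits directly beside the quaternary gem-dimethyl carbon C4 (methyls C18 and C19). Ring B holds the trisubstituted alkene C7=C8 with methyl C17, next to the C9 methine, whose chain is equatorial and whose hydrogen is anti to C20. There are six stereocentres, (2S,3R,5S,9R,10S,13S) in labdane numbering: C2–C3 on one side of C4, the contiguous set C5–C10–C9 across the ring fusion, and the isolated C13 methyl centre in the chain, which cannot be relayed from the rings. Fragile features are the cis hydroxy acetate (over-acylation or acyl migration), the primary acetate, and the electron-rich C7=C8 alkene, which competes in any late oxidation of ring A. The real difficulty is the pair of fully substituted carbons C4 and C10 flanking the trans ring fusion, together with placing both ring A oxygens on the face opposite the axial methyls. The key step uses the fact that C4 with its two methyls beside C3 is a disguised isopropenyl group: if C3 arrives as a carbene carbon on the isopropenyl alkene of a carvone-derived ring B, ring A closes and C18 is held in a cyclopropane (C3–C4–C18) that is later cut to the second methyl.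

## Logic of the disconnections

**30 ⇒ 29 ⇒ 28.** The acyl–oxygen bonds at O2 and O15 are cut, then the O–Si bond at O15. Acetates cannot survive the organometallic and dissolving-metal steps, so they must come last. The gain is a triol whose three hydroxyls differ strongly in hindrance. The demand is that acylation stops at the primary and the equatorial C2 hydroxyl and leaves the axial C3 hydroxyl beside C4.

**28 ⇒ 27 ⇒ 26.** The C7–H bond is replaced by a C7–O triflate, and the C2–O and C3–O bonds are cut back to a C2=C3 alkene. Keeping ring B as an electron-poor, tetrasubstituted vinyl triflate during the oxidation means only the ring A alkene can be dihydroxylated. Two stereocentres disappear. The demand is syn addition from the face anti to C20 and the axial C4 methyl.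

**26 ⇒ 24.** The C9–H bond and the O–S bond of the triflate are cut, giving the enone C7(=O)–C8=C9. The reductively generated enolate fixes the alkene position between C7 and C8 and sets C9 in the same operation. The demand is protonation at C9 on the axial trajectory anti to C20.

**24 ⇒ 23.** A 1,3-oxygen transposition moves the C7 carbonyl back to a tertiary allylic hydroxyl on C9. This turns the C9 substituent problem into a simple carbonyl addition. The demand is a clean allylic shift of a hindered tertiary chromate ester.

**23 ⇒ 22 ⇒ 20.** The C3–H bond is replaced by a C2–O triflate, and the bond C3–C18 is re-formed, so that the gem-dimethyl group and the C2=C3 alkene both derive from one cyclopropyl ketone. The gain is that C4 no longer has to be built as a quaternary carbon by alkylation. The demand is that only the exocyclic cyclopropane bond breaks and that the resulting enolate is trapped without equilibration. Ring B is inert at this stage because it is present as an allylic alkoxide.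

**20 ⇒ 10 + 16.** The C9–C11 bond is cut, which makes the route convergent and separates the C13 centre from the ring system. The demand is that the nucleophile chooses the hindered C9 carbonyl over the more accessible C2 carbonyl; the C2 ketone is therefore masked in the flask as its enolate.

**10 ⇒ 9.** The bonds C3–C4 and C3–C18 are cut (key step). Ring A and the cyclopropane vanish together, leaving a monocyclic diazomethyl ketone. The demand is chemoselective carbene transfer to the isopropenyl alkene.

**9 ⇒ 7 ⇒ 6.** The C2–C3 bond is cut (acylation of diazomethane), and the acid is traced to its methyl ester. C3 is brought in as a one-carbon unit. The demand is activation of a neopentyl-type acid without touching the isopropenyl group.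

**6 ⇒ 3 + 4, and 3 ⇒ 1.** The bonds C10–C1 and then C10–C20 are cut. Both are enolate alkylations on the same carbon, and the order (methyl first, acetate arm second) puts the arm trans to the isopropenyl group. The demand is alkylation anti to the C5 substituent.

**16 ⇒ 15 ⇒ 14 ⇒ 13 ⇒ 12 ⇒ 11.** These are functional-group changes only (iodide from alcohol, alcohol from ester, silyl ether, alcohol from acid), ending in a prochiral diester. The C13 centre is created by differentiating two enantiotopic ester groups. The demand is high enantiotopic selectivity, because an error at C13 gives a diastereomer that is remote from the rings and hard to remove.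

## Other disconnections considered

**Alternative 1:** The cut is C5–C10 and C8–C9, opening both rings to the acyclic triene A1. In A1, C9=C10 is a (Z)-alkylidene ester whose ester carbon is C20, C5–C8 is a 2-silyloxy diene, and the C1–C4 tether already carries the diol as an acetonide. The forward step is an intramolecular Diels–Alder reaction to the decalin A2.
- In its favour: two rings, two C–C bonds and the C5/C9/C10 set form in one pericyclic step, and C9 with its chain is fixed directly by the dienophile geometry. On this point the alternative is the better plan, since the chosen route needs steps 11, 14, 15 and 17 to install and set C9. The diol arriving already protected is at least the equal of the late osmylation in step 16, and there is no carbenoid chemoselectivity question.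
- Against it here: C20 arrives as an ester and must be taken down to a methyl group at a neopentyl position (reduction, activation, deoxygenation). The trans fusion depends on one of two closely balanced transition states of a 1,7,9-decatriene with a fully substituted dienophile carbon, and the facial bias rests only on the acetonide in the tether. A1 also needs three stereodefined alkenes and separate asymmetric steps for C2, C3 and C13.
- Comparison: after cyclisation the silyl enol ether of A2 still has to be turned into the C7=C8 alkene by the same triflate chemistry as in the chosen plan, so nothing is saved there. The chosen plan takes C5 from the chiral pool and C10 and C4 from substrate-controlled steps on a rigid ring, and it should be shorter overall.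

**Alternative 2:** The cut is C2–C3, giving the 2,3-seco dialdehyde A3. The forward step is ketyl–ketyl coupling with SmI2 (divalent samarium), closing ring A as the cis-diol A4.
- In its favour: both carbinol centres and ring A form in one step at the final oxidation level, with the cis relationship inherent to a samarium-bridged coupling. The C15 acetate can already be present, so only one acetylation remains. On end-game economy this is the better plan, since it replaces steps 12, 13 and 16 of the chosen route.
- Equal points: the last discrimination between the C2 and C3 hydroxyls is the same problem as in step 19. The required face (both oxygens anti to C20) is the one expected from a chair-like transition state, although this is less rigidly enforced than attack on a pre-formed ring alkene.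
- Against it here: all the difficulty moves into A3. Ring B must be made with C5, C9 and C10 contiguous, the chain and the C7=C8 alkene in place, and a hindered, non-enolisable aldehyde on quaternary C4 beside an enolisable one on C1, without ring A to guide the stereochemistry. The two aldehydes form ketyls at different rates, and aldol pathways are open. The match between the carvone isopropenyl group and C4 is lost, because that group would have to gain a formyl carbon.
- Comparison: the route is front-loaded and should be longer in total, though its last stage is shorter.

**Alternative 3:** The cut is C7–C8 and C9–C10, giving the ring A vinylcyclohexene A5 and the side-chain ynone A6. The forward step is an intermolecular Diels–Alder reaction to the 1,4-cyclohexadiene A7.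
- In its favour: it is the most convergent plan. The whole chain, ring B and quaternary C10 arrive in one step from two simple pieces, and A6 derives from the same half-ester as 16. On convergence this is the better plan. The regiochemistry is electronically matched (terminal diene carbon C7 to the β-carbon C8 of the ynone), which is an equal point, and the diol is again pre-formed.
- Against it here: the bond to C10 forms at a fully substituted diene terminus, so the reaction should be slow. The face of attack at C10 is controlled only by the distant acetonide, so a mixture at the quaternary centre is likely. A7 has the wrong unsaturation and oxidation pattern: the C11 carbonyl must be removed, C5=C6 reduced with H5 trans to C20, and the tetrasubstituted C8=C9 alkene moved against thermodynamics to C7=C8 while C9 is set, with no element in A7 to control this.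
- Comparison: assembly of the skeleton is shorter than in the chosen plan, but the path from A7 to 30 is longer and less secure. The chosen plan fixes C10 by alkylation of a ring enolate and C9 by a stereoelectronically controlled protonation.

Key step: step 5

Remarks on the chemistry:
- Labdane numbering is used for all ring compounds; carvone C1, C2, C3, C4, C5, C6 become C9, C8, C7, C6, C5, C10.
- The configuration at C5 is that of (S)-carvone throughout, and alkylation trans to the isopropenyl group gives C10 as 30 requires. The descriptors written for 9 and 10 were checked against 30 atom by atom.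
- The alkylating agent is methyl bromoacetate, not a tert-butyl ester. Acid strong enough to cleave a tert-butyl ester would protonate the isopropenyl group beside the new carboxyl and invite lactonisation; a methyl ester is cleaved by hydroxide.
- The C9 enone carbonyl is kept in 9 on purpose, because it deactivates C7=C8 toward the carbenoid.
- Compound 10 is written with the cyclopropane methylene C18 anti to C20. The opposite arrangement at C3/C4, if formed, would converge at 21.
- Pig liver esterase is assumed to give the (R) half-ester 12. If the (S) half-ester were obtained, reducing the ester end first would lead to the same iodide 16.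

## Route

Step 1
Reactants: 1 (S)-carvone
Product: 3 6-methylcarvone (epimers at the new methyl-bearing carbon; future C10), via carvone lithium enolate 2 (not isolated)
Conditions: LiN(i-Pr)2, THF, −78 °C; MeI, −78 → 0 °C
Reagents that add atoms: iodomethane, IC
Why: Kinetic deprotonation of the enone occurs at the α′ CH2 and the cross-conjugated enolate is C-methylated (enolate alkylation); the new centre is enolised again in step 2, so its configuration does not matter, and C5 is untouched.

Step 2
Reactants: 3 6-methylcarvone; 4 methyl bromoacetate
Product: 6 keto ester with the acetate arm trans and the C20 methyl cis to the isopropenyl group, via methylcarvone lithium enolate 5 (not isolated)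
Conditions: LiN(i-Pr)2, THF, −78 °C; 4, DMPU, −78 → −20 °C
Reagents that add atoms: none
Why: Enolate alkylation of the tetrasubstituted α′-enolate; the electrophile enters anti to the neighbouring isopropenyl group at C5, which sets quaternary C10 with the arm (C1) trans to C4, the relationship needed for a trans ring fusion.

Step 3
Reactants: 6 keto ester
Product: 7 keto acid
Conditions: LiOH, THF/MeOH/H2O, rt; then 1 M HCl
Reagents that add atoms: lithium hydroxide, [Li+].[OH-]
Why: Saponification of an unhindered methyl ester; C10 is quaternary and cannot epimerise, and the basic medium leaves the isopropenyl alkene alone.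

Step 4
Reactants: 7 keto acid
Product: 9 diazomethyl ketone (6-(3-diazo-2-oxopropyl)-6-methylcarvone; arm trans to isopropenyl), via acid chloride 8 (not isolated)
Conditions: (COCl)2, DMF (cat.), CH2Cl2, 0 °C → rt; concentrate; CH2N2 (excess), Et2O, 0 °C
Reagents that add atoms: diazomethane, C=[N+]=[N-]
Why: Arndt–Eistert-type acylation of diazomethane by the acid chloride, with a second equivalent taking up the HCl; the neutral, cold conditions avoid protonation of the isopropenyl group and bring in C3 as the future carbene carbon.

Step 5
Reactants: 9 diazomethyl ketone
Product: 10 tricyclic diketone (ring B enone; ring A C2 ketone; cyclopropane C3–C4–C18)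
Conditions: Cu(acac)2 (5 mol %), toluene, 100 °C, slow addition of 9 at high dilution
Reagents that add atoms: none
Why: Cu(acac)2 (divalent copper) is reduced by the diazo compound to the active monovalent copper species, which binds 9 at the diazo carbon and loses N2 to give an electrophilic copper carbenoid at C3. The carbenoid adds to the nucleophilic 1,1-disubstituted alkene C4=C18 in a concerted but asynchronous [2+1] addition, bonding first to terminal C18 and then to C4; the closest known reaction type is the copper-catalysed intramolecular cyclopropanation of unsaturated diazomethyl ketones to bicyclo[4.1.0]heptan-2-ones. Ring A (C10, C1, C2, C3, C4, C5) closes in the 6-exo sense through the C3–C4 bond, with C18 outside it, and the three-membered ring (C3, C4, C18) closes through the second bond from C3 to C18. The ring fusion is trans because the arm and the isopropenyl group were already placed trans on ring B in step 2. C4 is set by the alkene face that meets the carbenoid, governed by the C5 centre through the rotamer with C18 syn to H5, so that the arm passes under the ring and away from the axial C20 methyl; C3 follows from C4 because a cyclopropane fused to a six-membered ring must be cis. Both new centres are erased in step 12, so a mixture here would converge. The step needs selectivity for the isopropenyl alkene over C7=C8, over the lone pairs of the C9 carbonyl oxygen (six-membered carbonyl ylide) and over C–H insertion: C7=C8 is deactivated by conjugation and would give a bridged ring, copper carbenoids are less prone than dirhodium carbenoids to ylide formation and insertion, and slow addition suppresses carbene dimerisation.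

Step 6
Reactants: 11 dimethyl 3-methylglutarate
Product: 12 methyl hydrogen (R)-3-methylglutarate
Conditions: pig liver esterase, phosphate buffer pH 7/MeOH (4:1), 0 °C, pH-stat with 1 M NaOH; then HCl to pH 2
Reagents that add atoms: water, O
Why: Enzymatic desymmetrisation of a prochiral diester; the esterase should hydrolyse one enantiotopic ester group preferentially and so create the C13 centre, with the acid end destined to become C15.

Step 7
Reactants: 12 methyl hydrogen (R)-3-methylglutarate
Product: 13 methyl (R)-5-hydroxy-3-methylpentanoate
Conditions: BH3·SMe2, THF, −10 °C → rt; MeOH, H2O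
Reagents that add atoms: none
Why: Borane reduces a carboxylic acid through its acyloxyborane much faster than an ester, so only the acid end becomes the alcohol; the product is silylated promptly to prevent lactonisation.

Step 8
Reactants: 13 methyl (R)-5-hydroxy-3-methylpentanoate
Product: 14 methyl (R)-5-[(tert-butyldimethylsilyl)oxy]-3-methylpentanoate
Conditions: TBSCl, imidazole, DMF, rt
Reagents that add atoms: tert-butyldimethylsilyl chloride, CC(C)(C)[Si](C)(C)Cl
Why: Standard silylation of a primary alcohol; the silyl ether tolerates alkyllithium, dissolving metal, chromium and palladium steps later on.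

Step 9
Reactants: 14 silyl ether ester
Product: 15 (S)-5-[(tert-butyldimethylsilyl)oxy]-3-methylpentan-1-ol
Conditions: LiAlH4, Et2O, 0 °C; H2O
Reagents that add atoms: none
Why: Hydride reduction of the ester to the primary alcohol; the stereocentre is remote from the reacting carbon (the descriptor changes only through priorities).

Step 10
Reactants: 15 mono-protected diol
Product: 16 tert-butyl{[(R)-5-iodo-3-methylpentyl]oxy}dimethylsilane
Conditions: I2, PPh3, imidazole, CH2Cl2, 0 °C → rt
Reagents that add atoms: iodine, [I][I]
Why: Appel-type iodination through the alkoxyphosphonium iodide with SN2 displacement at the primary carbon; the iodide is the precursor of the C11 nucleophile.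

Step 11
Reactants: 10 tricyclic diketone; 16 side-chain iodide
Product: 20 C9 tertiary allylic alcohol bearing the side chain (C2 ketone and cyclopropane intact; C9 configuration immaterial), via C2 lithium enolate 17 (not isolated), via side-chain alkyllithium 18 (not isolated), via side-chain organocerium 19 (not isolated)
Conditions: 10, LiN(i-Pr)2 (1.05 equiv), THF, −78 °C; separately 16, t-BuLi (2.1 equiv), Et2O, −78 °C, then CeCl3, THF, −78 °C; combine, −78 → −40 °C; H2O
Reagents that add atoms: none
Why: The only acidic α-hydrogens of 10 are at C1, so one equivalent of amide base converts the C2 ketone into its enolate, which protects it in the flask (enolate as a transient protecting group); the weakly basic organocerium reagent then adds 1,2 to the hindered, non-enolisable C9 enone carbonyl. Iodine–lithium exchange with two equivalents of t-BuLi gives the primary alkyllithium cleanly; the C9 configuration is lost in step 14.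

Step 12
Reactants: 20 C9 tertiary allylic alcohol
Product: 22 C2 enol triflate with C2=C3 and gem-dimethyl C4 (C9 hydroxyl free), via dilithium enolate alkoxide 21 (not isolated)
Conditions: Li (2.2 equiv), NH3(l)/THF, −78 °C; evaporate NH3; PhNTf2 (1.2 equiv), THF, −78 → 0 °C
Reagents that add atoms: N-phenylbis(trifluoromethanesulfonimide), O=S(=O)(N(c1ccccc1)S(=O)(=O)C(F)(F)F)C(F)(F)F
Why: Dissolving-metal opening of the cyclopropyl ketone: the exocyclic C3–C18 bond overlaps best with the C2 carbonyl π system and gives a primary carbanion, so it is the bond that breaks, turning C18 into the second methyl on C4 and leaving the enolate fixed between C2 and C3. The hydroxyl of 20 supplies the single proton, the allylic alkoxide and the isolated alkene are inert to the metal, and the enolate oxygen is sulfonylated much faster than the hindered tertiary alkoxide.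

Step 13
Reactants: 22 C2 enol triflate
Product: 23 ring A C2=C3 alkene (C9 tertiary allylic alcohol retained)
Conditions: Pd(OAc)2 (5 mol %), PPh3, Bu3N, HCO2H, DMF, 60 °C
Reagents that add atoms: none
Why: Palladium-catalysed formate reduction of a vinyl triflate (oxidative addition to zerovalent palladium, formate exchange, loss of CO2, reductive elimination); the unactivated tertiary allylic alcohol does not ionise under these buffered conditions.

Step 14
Reactants: 23 tertiary allylic alcohol
Product: 24 enone C7(=O)–C8=C9 with the chain on C9 (C2=C3 alkene retained)
Conditions: [C5H5NH][CrO3Cl] (pyridinium chlorochromate, 2.5 equiv), 4 Å molecular sieves, CH2Cl2, rt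
Reagents that add atoms: pyridinium chlorochromate, [O-][Cr](=O)(=O)Cl.c1cc[nH+]cc1
Why: Babler–Dauben oxidative transposition: the tertiary chromate ester undergoes a [3,3] shift to the secondary C7 chromate, which is oxidised to the ketone; the isolated ring A alkene and the silyl ether are not affected by hexavalent chromium under these conditions.

Step 15
Reactants: 24 enone
Product: 26 C7 enol triflate with C7=C8 and H9 anti to C20, via C7 lithium enolate 25 (not isolated)
Conditions: Li (2.5 equiv), t-BuOH (1.0 equiv), NH3(l)/THF, −78 °C; isoprene; evaporate NH3; PhNTf2, THF, −78 → 0 °C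
Reagents that add atoms: N-phenylbis(trifluoromethanesulfonimide), O=S(=O)(N(c1ccccc1)S(=O)(=O)C(F)(F)F)C(F)(F)F
Why: Dissolving-metal reduction of the enone: the β-carbon C9 is protonated on the axial trajectory, anti to the axial C20 methyl, through a chair-like ring B, which sets C9 with the chain equatorial (also the more stable arrangement). The enolate is trapped where it forms, fixing the alkene between C7 and C8; the isolated C2=C3 alkene is not reduced.

Step 16
Reactants: 26 C7 enol triflate
Product: 27 2,3-cis-diol (both oxygens anti to C20; C7 triflate retained)
Conditions: OsO4 (5 mol %), NMO, acetone/H2O, rt; aq. Na2SO3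
Reagents that add atoms: osmium tetroxide, O=[Os](=O)(=O)=O; N-methylmorpholine N-oxide, C[N+]1([O-])CCOCC1
Why: Catalytic syn-dihydroxylation through a cyclic osmate ester: the top face of C2=C3 is blocked by the axial C20 and the axial C4 methyl, so both oxygens enter from the opposite face, setting C2 (equatorial oxygen) and C3 (axial oxygen) together. The tetrasubstituted, electron-poor vinyl triflate is not attacked, which is why ring B is still masked at this point.

Step 17
Reactants: 27 diol triflate
Product: 28 C7=C8 alkene diol (15-O-silyl)
Conditions: Pd(OAc)2 (5 mol %), PPh3, Bu3N, HCO2H, DMF, 70 °C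
Reagents that add atoms: none
Why: Palladium-catalysed formate reduction of the hindered vinyl triflate replaces the C7 oxygen by hydrogen and reveals the trisubstituted C7=C8 alkene without migration; free hydroxyls are tolerated.

Step 18
Reactants: 28 silyl ether diol
Product: 29 triol (2,3,15-trihydroxy compound)
Conditions: Bu4NF, THF, 0 °C → rt
Reagents that add atoms: none
Why: Fluoride cleavage of the primary silyl ether, driven by the strong Si–F bond; nothing else in the molecule is fluoride-sensitive.

Step 19
Reactants: 29 triol
Product: 30 target (2,15-diacetate with free axial C3 hydroxyl)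
Conditions: Ac2O (2.2 equiv), pyridine, CH2Cl2, 0 °C
Reagents that add atoms: acetic anhydride, CC(=O)OC(C)=O
Why: Kinetically controlled acylation: the primary C15 hydroxyl and the equatorial C2 hydroxyl react much faster than the axial C3 hydroxyl, which is shielded by the adjacent gem-dimethyl carbon, so the reaction should stop at the diacetate without an acyl-transfer catalyst.

## Compound list

1 | (S)-carvone | CC1=CC[C@@H](CC1=O)C(C)=C | starting material
2 | lithium enolate of (S)-carvone, deprotonated at the α′ CH2 (future C10) | CC1=CC[C@@H](C=C1[O-])C(C)=C.[Li+] | intermediate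
3 | 6-methylcarvone: (S)-carvone methylated at the α′ carbon, both epimers at that carbon (trans expected to predominate), isopropenyl centre unchanged | CC1=CC[C@@H](C(C)C1=O)C(C)=C | intermediate
4 | methyl bromoacetate | COC(=O)CBr | starting material
5 | lithium enolate of 6-methylcarvone (tetrasubstituted, at the future C10) | CC1=CC[C@@H](C(C)=C1[O-])C(C)=C.[Li+] | intermediate
6 | methyl 2-[(1R,6R)-1,3-dimethyl-2-oxo-6-(prop-1-en-2-yl)cyclohex-3-en-1-yl]acetate; acetate arm trans, methyl cis to the isopropenyl group | COC(=O)C[C@@]1(C)C(=O)C(C)=CC[C@@H]1C(C)=C | intermediate
7 | 2-[(1R,6R)-1,3-dimethyl-2-oxo-6-(prop-1-en-2-yl)cyclohex-3-en-1-yl]acetic acid | OC(=O)C[C@@]1(C)C(=O)C(C)=CC[C@@H]1C(C)=C | intermediate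
8 | acid chloride of 7 | ClC(=O)C[C@@]1(C)C(=O)C(C)=CC[C@@H]1C(C)=C | intermediate
9 | 1-diazo-3-[(1R,6R)-1,3-dimethyl-2-oxo-6-(prop-1-en-2-yl)cyclohex-3-en-1-yl]propan-2-one (6-(3-diazo-2-oxopropyl)-6-methylcarvone, arm trans to isopropenyl) | [N-]=[N+]=CC(=O)C[C@@]1(C)C(=O)C(C)=CC[C@@H]1C(C)=C | intermediate
10 | tricyclic diketone: ring B 8-methyl-7-en-9-one, ring A 2-ketone, cyclopropane C3–C4–C18 with C18 anti to C20, methyl C19 on C4, methyl C20 on C10, H5 anti to C20 | O=C1C[C@@]2(C)C(=O)C(C)=CC[C@@H]2[C@@]3(C)C[C@@H]13 | intermediate
11 | dimethyl 3-methylglutarate | COC(=O)CC(C)CC(=O)OC | starting material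
12 | methyl hydrogen (R)-3-methylglutarate ((R)-5-methoxy-3-methyl-5-oxopentanoic acid) | OC(=O)C[C@@H](C)CC(=O)OC | intermediate
13 | methyl (R)-5-hydroxy-3-methylpentanoate | OCC[C@@H](C)CC(=O)OC | intermediate
14 | methyl (R)-5-[(tert-butyldimethylsilyl)oxy]-3-methylpentanoate | CC(C)(C)[Si](C)(C)OCC[C@@H](C)CC(=O)OC | intermediate
15 | (S)-5-[(tert-butyldimethylsilyl)oxy]-3-methylpentan-1-ol | CC(C)(C)[Si](C)(C)OCC[C@@H](C)CCO | intermediate
16 | tert-butyl{[(R)-5-iodo-3-methylpentyl]oxy}dimethylsilane | CC(C)(C)[Si](C)(C)OCC[C@@H](C)CCI | intermediate
17 | lithium enolate of 10 at C2 (C1=C2), C9 enone free | [Li+].[O-]C1=C[C@@]2(C)C(=O)C(C)=CC[C@@H]2[C@@]3(C)C[C@@H]13 | intermediate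
18 | 5-[(tert-butyldimethylsilyl)oxy]-3-methylpentyllithium (same configuration as 16) | CC(C)(C)[Si](C)(C)OCC[C@@H](C)CC[Li] | intermediate
19 | dichloro{5-[(tert-butyldimethylsilyl)oxy]-3-methylpentyl}cerium (same configuration as 16) | CC(C)(C)[Si](C)(C)OCC[C@@H](C)CC[Ce](Cl)Cl | intermediate
20 | C9 tertiary allylic alcohol: 10 with the silyloxy side chain and a hydroxyl on C9 (either configuration at C9; chain expected mainly anti to C20), C7=C8, C2 ketone and cyclopropane intact | CC(C)(C)[Si](C)(C)OCC[C@@H](C)CCC1(O)C(C)=CC[C@@H]2[C@@]3(C)C[C@H]3C(=O)C[C@@]12C | intermediate
21 | dilithium salt: C2–C3 enolate with gem-dimethyl C4, and C9 alkoxide | [Li+].[Li+].CC(C)(C)[Si](C)(C)OCC[C@@H](C)CCC1([O-])C(C)=CC[C@@H]2C(C)(C)C=C([O-])C[C@@]12C | intermediate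
22 | C2 enol triflate (C2=C3), 4,4-dimethyl, C9 tertiary allylic alcohol, C7=C8, 15-O-silyl | CC(C)(C)[Si](C)(C)OCC[C@@H](C)CCC1(O)C(C)=CC[C@@H]2C(C)(C)C=C(OS(=O)(=O)C(F)(F)F)C[C@@]12C | intermediate
23 | 2,7-diene with C9 tertiary allylic alcohol, 15-O-silyl | CC(C)(C)[Si](C)(C)OCC[C@@H](C)CCC1(O)C(C)=CC[C@@H]2C(C)(C)C=CC[C@@]12C | intermediate
24 | 15-silyloxy-ent-labda-2,8-dien-7-one (enone C7=O, C8=C9) | CC(C)(C)[Si](C)(C)OCC[C@@H](C)CCC1=C(C)C(=O)C[C@@H]2C(C)(C)C=CC[C@@]12C | intermediate
25 | lithium C7–C8 enolate with H9 anti to C20 | [Li+].CC(C)(C)[Si](C)(C)OCC[C@@H](C)CC[C@@H]1C(C)=C([O-])C[C@@H]2C(C)(C)C=CC[C@@]12C | intermediate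
26 | 15-silyloxy-ent-labda-2,7-dien-7-yl triflate (H9 anti to C20, chain equatorial) | CC(C)(C)[Si](C)(C)OCC[C@@H](C)CC[C@@H]1C(C)=C(OS(=O)(=O)C(F)(F)F)C[C@@H]2C(C)(C)C=CC[C@@]12C | intermediate
27 | 2,3-cis-diol C7 triflate (O2 equatorial, O3 axial, both anti to C20), 15-O-silyl | CC(C)(C)[Si](C)(C)OCC[C@@H](C)CC[C@@H]1C(C)=C(OS(=O)(=O)C(F)(F)F)C[C@@H]2C(C)(C)[C@@H](O)[C@@H](O)C[C@@]12C | intermediate
28 | 15-O-(tert-butyldimethylsilyl)-ent-labd-7-ene-2,3,15-triol (cis-2,3-diol) | CC(C)(C)[Si](C)(C)OCC[C@@H](C)CC[C@@H]1C(C)=CC[C@@H]2C(C)(C)[C@@H](O)[C@@H](O)C[C@@]12C | intermediate
29 | ent-labd-7-ene-2,3,15-triol (cis-2,3-diol, both hydroxyls anti to C20) | OCC[C@@H](C)CC[C@@H]1C(C)=CC[C@@H]2C(C)(C)[C@@H](O)[C@@H](O)C[C@@]12C | intermediate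
30 | CNP0144124.1: (2S,3R,5S,9R,10S,13S)-3-hydroxylabd-7-ene-2,15-diyl diacetate (labdane numbering; ent-labdane) | CC(=O)OCC[C@@H](C)CC[C@@H]1C(C)=CC[C@@H]2C(C)(C)[C@@H](O)[C@@H](OC(C)=O)C[C@@]12C | target

## Step count and least certain steps

Total: 19 steps. Longest linear sequence: 14 steps (steps 1–5 and 11–19; the side-chain branch, steps 6–10 and 11–19, is equally long).

**Step 5 (key step).** The most likely failure is capture of the carbenoid by a lone pair of the C9 carbonyl oxygen. The arm on C10 can bring C3 within reach of that oxygen, which gives a six-membered carbonyl ylide that then decomposes; carbene dimerisation is a second risk if addition is not slow enough. The fallback removes the carbonyl during the cyclisation. It sets out from 9 and returns at 10. Luche reduction of 9 (NaBH4, CeCl3, MeOH, −78 °C; the diazo-substituted carbonyl is the less electrophilic one) gives the C9 allylic alcohol F1. Silylation (Et3SiCl, imidazole, DMF) gives the triethylsilyl ether F2. Cyclisation with Cu(acac)2 as in step 5 gives the silyloxy cyclopropyl ketone F3; the ring alkene is then no longer deactivated, but attack on it would require a bridged ring. Bu4NF gives the allylic alcohol F4, and MnO2 in CH2Cl2 oxidises it to 10.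

**Step 11.** The most likely failure is incomplete or unselective enolisation, so that part of the organocerium reagent adds to the more accessible C2 carbonyl; deprotonation at C6 of the enone, which would lower conversion at C9, is a second risk. The fallback replaces the transient enolate by a covalent protecting group. It sets out from 10 and returns at 20. Selective ketalisation of the saturated C2 ketone (ethylene glycol, pyridinium p-toluenesulfonate, toluene, reflux with azeotropic removal of water) gives the dioxolane F5. Addition of 19 as in step 11 gives the ketal tertiary alcohol F6. Mild transketalisation (pyridinium p-toluenesulfonate, acetone/H2O, rt), chosen to spare the tertiary allylic alcohol, gives 20.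

**Step 12.** The most likely failures are sulfonylation of the C9 alkoxide followed by ionisation of the resulting tertiary allylic triflate, and proton transfer that quenches or scrambles the enolate before it meets the triflating agent. The fallback separates electron transfer from sulfonylation and caps the alkoxide. It sets out from 20 and returns at 22. Reduction with Li in NH3/THF followed by Me3SiCl/Et3N gives the bis-silylated compound (C2 trimethylsilyl enol ether, C9 trimethylsilyl ether) F7. MeLi in THF at 0 °C regenerates the lithium enolate regiospecifically, and PhNTf2 gives the enol triflate C9 trimethylsilyl ether F8. K2CO3 in MeOH removes the tertiary silyl ether to give 22.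

**Step 16.** The most likely failure is a slow osmylation of the alkene beside quaternary C4, so that long exposure to the aqueous amine oxide erodes the vinyl triflate. The fallback moves the oxidation to a stage without a triflate and carries the diol protected. It sets out from 24 and returns at 29. Osmylation of 24 (OsO4, NMO; the tetrasubstituted enone is inert) gives the diol enone F9. 2,2-Dimethoxypropane with pyridinium p-toluenesulfonate gives the acetonide enone F10. Reduction and trapping as in step 15 gives the acetonide C7 triflate F11, and palladium-catalysed formate reduction as in step 17 gives the acetonide alkene F12. Aqueous HCl in THF removes the acetonide and the silyl ether together to give 29.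

**Step 19.** The most likely failure is over-acylation at the C3 hydroxyl, or acyl migration between the cis oxygens during work-up. The fallback separates the two acylations and uses tin to direct the secondary one. It sets out from 28 and returns at 30. Bu2SnO in toluene at reflux gives the 2,3-O-dibutylstannylene acetal F13. AcCl at 0 °C acylates its equatorial oxygen to give the 2-acetate 15-silyl ether F14. HF·pyridine in THF (non-basic, to avoid migration) gives the 2-acetate 3,15-diol F15. Ac2O (1.1 equiv) with 2,4,6-collidine at −20 °C acetylates only the primary hydroxyl to give 30.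

## Further compounds

F1 | step 5 | C9 allylic alcohol of the diazomethyl ketone (either configuration at C9) | [N-]=[N+]=CC(=O)C[C@@]1(C)C(O)C(C)=CC[C@@H]1C(C)=C
F2 | step 5 | C9 triethylsilyl ether of the diazomethyl ketone | [N-]=[N+]=CC(=O)C[C@@]1(C)C(O[Si](CC)(CC)CC)C(C)=CC[C@@H]1C(C)=C
F3 | step 5 | tricyclic cyclopropyl ketone with C9 triethylsilyloxy group and C7=C8 | O=C1C[C@@]2(C)C(O[Si](CC)(CC)CC)C(C)=CC[C@@H]2[C@@]3(C)C[C@@H]13
F4 | step 5 | tricyclic cyclopropyl ketone with C9 allylic hydroxyl | O=C1C[C@@]2(C)C(O)C(C)=CC[C@@H]2[C@@]3(C)C[C@@H]13
F5 | step 11 | C2 ethylene ketal of 10 | O1CCOC12C[C@@]3(C)C(=O)C(C)=CC[C@@H]3[C@@]4(C)C[C@@H]24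
F6 | step 11 | C2 ethylene ketal of 20 | CC(C)(C)[Si](C)(C)OCC[C@@H](C)CCC1(O)C(C)=CC[C@@H]2[C@@]3(C)C[C@H]3C4(OCCO4)C[C@@]12C
F7 | step 12 | C2 trimethylsilyl enol ether (C2=C3, 4,4-dimethyl) with C9 trimethylsilyl ether | CC(C)(C)[Si](C)(C)OCC[C@@H](C)CCC1(O[Si](C)(C)C)C(C)=CC[C@@H]2C(C)(C)C=C(O[Si](C)(C)C)C[C@@]12C
F8 | step 12 | C2 enol triflate with C9 trimethylsilyl ether | CC(C)(C)[Si](C)(C)OCC[C@@H](C)CCC1(O[Si](C)(C)C)C(C)=CC[C@@H]2C(C)(C)C=C(OS(=O)(=O)C(F)(F)F)C[C@@]12C
F9 | step 16 | 2,3-cis-diol of enone 24 (oxygens anti to C20) | CC(C)(C)[Si](C)(C)OCC[C@@H](C)CCC1=C(C)C(=O)C[C@@H]2C(C)(C)[C@@H](O)[C@@H](O)C[C@@]12C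
F10 | step 16 | 2,3-acetonide of F9 | CC(C)(C)[Si](C)(C)OCC[C@@H](C)CCC1=C(C)C(=O)C[C@@H]2C(C)(C)[C@@H](O3)[C@@H](OC3(C)C)C[C@@]12C
F11 | step 16 | 2,3-acetonide C7 enol triflate (C7=C8, H9 anti to C20) | CC(C)(C)[Si](C)(C)OCC[C@@H](C)CC[C@@H]1C(C)=C(OS(=O)(=O)C(F)(F)F)C[C@@H]2C(C)(C)[C@@H](O3)[C@@H](OC3(C)C)C[C@@]12C
F12 | step 16 | 2,3-acetonide of 28 | CC(C)(C)[Si](C)(C)OCC[C@@H](C)CC[C@@H]1C(C)=CC[C@@H]2C(C)(C)[C@@H](O3)[C@@H](OC3(C)C)C[C@@]12C
F13 | step 19 | 2,3-O-dibutylstannylene acetal of 28 | CC(C)(C)[Si](C)(C)OCC[C@@H](C)CC[C@@H]1C(C)=CC[C@@H]2C(C)(C)[C@@H](O3)[C@@H](O[Sn]3(CCCC)CCCC)C[C@@]12C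
F14 | step 19 | 2-O-acetyl-15-O-(tert-butyldimethylsilyl) triol | CC(C)(C)[Si](C)(C)OCC[C@@H](C)CC[C@@H]1C(C)=CC[C@@H]2C(C)(C)[C@@H](O)[C@@H](OC(C)=O)C[C@@]12C
F15 | step 19 | 2-O-acetyl triol with free C3 and C15 hydroxyls | OCC[C@@H](C)CC[C@@H]1C(C)=CC[C@@H]2C(C)(C)[C@@H](O)[C@@H](OC(C)=O)C[C@@]12C
A1 | alternative 1 | acyclic triene: (Z)-alkylidene methyl ester at C9=C10, (E,Z)-2-silyloxy diene C5–C8, 2,3-acetonide, 15-O-silyl | CC(C)(C)[Si](C)(C)OCC[C@@H](C)CC/C=C(\C(=O)OC)C[C@H](O1)[C@H](OC1(C)C)C(C)(C)/C=C/C(O[Si](C)(C)C(C)(C)C)=C/C
A2 | alternative 1 | trans-decalin with C20 methyl ester, ring B silyl enol ether (C6=C7), 2,3-acetonide, 15-O-silyl | CC(C)(C)[Si](C)(C)OCC[C@@H](C)CC[C@@H]1[C@H](C)C(O[Si](C)(C)C(C)(C)C)=C[C@@H]2C(C)(C)[C@@H](O3)[C@@H](OC3(C)C)C[C@@]12C(=O)OC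
A3 | alternative 2 | 2,3-seco dialdehyde: ring B with CH2CHO on C10, C(CH3)2CHO on C5, chain with 15-acetate on C9 | CC(=O)OCC[C@@H](C)CC[C@@H]1C(C)=CC[C@H](C(C)(C)C=O)[C@@]1(C)CC=O
A4 | alternative 2 | ent-labd-7-ene-2,3,15-triol 15-acetate (cis-2,3-diol) | CC(=O)OCC[C@@H](C)CC[C@@H]1C(C)=CC[C@@H]2C(C)(C)[C@@H](O)[C@@H](O)C[C@@]12C
A5 | alternative 3 | ring A diene: 1-vinylcyclohexene with methyl on the ring alkene carbon (C10), gem-dimethyl C4, 2,3-acetonide | C=CC1=C(C)C[C@H](O2)[C@H](OC2(C)C)C1(C)C
A6 | alternative 3 | side-chain ynone: 7-silyloxy-5-methylhept-2-yn-4-one | CC#CC(=O)C[C@H](C)CCO[Si](C)(C)C(C)(C)C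
A7 | alternative 3 | 11-oxo-ent-labda-5,8-diene 2,3-acetonide 15-silyl ether | CC1=C(C(=O)C[C@H](C)CCO[Si](C)(C)C(C)(C)C)[C@]2(C)C[C@H](O3)[C@H](OC3(C)C)C(C)(C)C2=CC1
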